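The earlier runs and the new flask are simulated on assumed constants, noise included.

3.0 h is the longest this flask may stand, so the open choice for the next run is the charge: keep the partner at full amount, or cut it to spare material.

in all of them: partner 0.308 M (fed, over 3.0 min)

|  | starting material | remark | time |
|---|---|---|---|
| south | 0.077 M | the very flask that is asked about, followed so far; the fed solution adds 0.20 times the starting volume |  |
| west | 0.052 M | run made earlier; the fed solution adds 0.20 times the starting volume |  |
| flask | 0.077 M | the fed solution adds 0.20 times the starting volume | 3.0 h |

| run | time / min | triple product / % | starting material / % |
|---|---|---|---|
| south | 30.0 | 9.6 | 21.0 |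
| south | 40.0 | 14.5 | 13.3 |
| west | 30.0 | 10.5 | 19.4 |
| west | 40.0 | 15.9 | 11.6 |
| west | 60.0 | 24.0 | 4.9 |
| west | 80.0 | 28.2 | 1.4 |
| west | 120 | 28.6 | 0 |

(scatter of a reading: 0.3 percentage points)

- amounts are per litre of the starting volume; all of the dose is in the solution fed
- the earlier runs were read with a standard deviation of 0.3 percentage points

1. when, up to 3.0 h, the flask holds most triple product
2. the amount of triple product, in percent of the starting material charged, at that time

In this flask 4.00 is the figure I carry: the partner equivalents, partner charged per starting material charged. I read triple product as 3 partners on one starting material. That leaves this flask 1.00 equivalent to spare, so by my count partner is not the limiting reagent. Half the charge gives 2.00 equivalents, and then triple product could take at most 66.7% of the starting material. West, at 5.92 equivalents, reads 28.6% at 120 min. South, with fewer equivalents, reads 14.5% against west's 15.9% at 40.0 min. I keep the full charge, and I expect the peak to come with partner still in the flask.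

The forecast gives 28.5% at 1.9 h, judging that “triple product is also being consumed”.

    bis adduct → decomposed reagent (k = 0.0102 /min)
    partner + triple product → tetra adduct (k = 0.0922 /M/min)
    partner + bis adduct → triple product (k = 0.384 /M/min)
    starting material + partner → single product (k = 0.252 /M/min)
    partner + single product → bis adduct (k = 0.0928 /M/min)

The flask gives 28.2% at 1.93 h, so the forecast holds within its margin. With half the partner, this flask's highest amount of triple product is 16.3%, so the full charge stays. At the best time this flask still holds 38.4% of its partner, so it has spent 2.46 of its 4.00 equivalents, fewer than 3.

A neighbour flask, charged with 0.31 M of starting material, has 0.994 equivalent, so triple product could take at most 33.1% there. Computed, that neighbour flask ends at 3.00 h with 0.0801% of its partner, 6.25% triple product, and most of its material as single product, 55.0%.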